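**Retrosynthetic overview**
1. The target comes from diol 27 by two Yamaguchi-type angeloylations (primary hydroxyl first, then the secondary one); 27 comes from acetonide 26 of the tricyclic enone.
2. Key disconnection: the cyclobutane bond between the ring CH next to the ketone and the ring CH that carries the quaternary C(CH3)(CH2O) carbon. It is made by a ring-contracting 1,2-shift of that second CH from the carbinol carbon of a bridgehead alkoxide onto the neighbouring endo-mesylate carbon (24 to 26).
3. Enabling feature: in the bicyclo[3.1.1]hept-3-en-2-one core the ketone carbon is bonded directly to the cyclobutane CH that must receive the new bond, so the migrating CH is the one-carbon bridge of an isomeric 1-oxy-norbornene. That norbornene, with the seven-membered ring already attached (longifolane-type skeleton), is a cyclopentadiene Diels–Alder adduct.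
4. Norbornene 22 comes from an intramolecular Diels–Alder reaction of silyloxycyclopentadiene 21 with a tethered (E)-alkenyl boronate, whose boron later becomes the endo leaving group. Enone 20 comes from a gold-catalysed Rautenstrauch rearrangement of enynyl pivalate 18. The quaternary carbon and the carbinol are set by iridium-catalysed tert-(hydroxy)prenylation of 1 with 2; the vinyl and hydroxymethyl groups of that adduct then exchange roles (vinyl becomes the ring CH2O, hydroxymethyl becomes the alkyne carbon).
5. Ring order: temporary dioxane (step 4), then the cyclopentenone ring (step 11), then norbornene and seven-membered ring together (step 12), then cyclobutane and cyclohexenone together (step 15).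

Key step: step 15

Assumption: the tert-(hydroxy)prenylation is taken to give the anti diol (new hydroxyl anti to the hydroxymethyl group when the chain through the vinyl group is drawn zigzag), and the (S)-Tol-BINAP iridium catalyst is taken to give its (2R,3R) enantiomer 4; if the sense of enantioinduction is the opposite, the (R)-ligand is used.
Assumption: compounds 1, 2, 12 and 28 are taken as commercial.

Step 1
Reactants: 1 5-(trimethylsilyl)pent-4-yn-1-ol; 2 2-methyl-2-vinyloxirane (isoprene monoxide, racemic)
Product: 4 (2R,3R)-2-ethenyl-2-methyl-7-(trimethylsilyl)hept-6-yne-1,3-diol, via 5-(trimethylsilyl)pent-4-ynal 3 (not isolated)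
Conditions: preformed π-allyl iridium C,O-benzoate complex from [Ir(cod)Cl]2, (S)-Tol-BINAP, 4-cyano-3-nitrobenzoic acid and allyl acetate (5 mol%), K3PO4 (5 mol%), THF, 60 °C
Reagents that add atoms: none
Why: Iridium-catalysed transfer-hydrogenative carbonyl tert-(hydroxy)prenylation: 1 is dehydrogenated to aldehyde 3, the iridium hydride opens the vinyl epoxide to an (E)-σ-allyl species, and addition through a chair-like six-membered transition state with the hydroxymethyl group pseudo-equatorial and the methyl group pseudo-axial places the new hydroxyl anti to CH2OH (anti diol), the bisphosphine choosing the aldehyde face.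

Step 2
Reactants: 4 (2R,3R)-2-ethenyl-2-methyl-7-(trimethylsilyl)hept-6-yne-1,3-diol
Product: 5 (2R,3R)-2-ethenyl-3-hydroxy-2-methyl-7-(trimethylsilyl)hept-6-yn-1-yl 2,2-dimethylpropanoate
Conditions: PivCl (1.1 equiv), pyridine, CH2Cl2, 0 °C
Reagents that add atoms: pivaloyl chloride, CC(C)(C)C(Cl)=O
Why: Selective acylation of the primary hydroxyl over the secondary hydroxyl flanked by the quaternary carbon; it marks the original hydroxymethyl group as the future aldehyde carbon, and the pivalate is chosen because it migrates slowly.

Step 3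
Reactants: 5 (2R,3R)-2-ethenyl-3-hydroxy-2-methyl-7-(trimethylsilyl)hept-6-yn-1-yl 2,2-dimethylpropanoate
Product: 7 (2R,3R)-3-hydroxy-2-(hydroxymethyl)-2-methyl-7-(trimethylsilyl)hept-6-yn-1-yl 2,2-dimethylpropanoate, via 1,2,4-trioxolane 6 (not isolated)
Conditions: O3, CH2Cl2, −78 °C (Sudan red 7B end point); then NaBH4, MeOH, −78 to 0 °C
Reagents that add atoms: ozone, [O-][O+]=O
Why: Ozonolysis with reductive borohydride work-up; the terminal alkene is cleaved much faster than the silylated alkyne, the ozonide is reduced directly to the primary alcohol so that no retro-aldol-prone β-hydroxy aldehyde accumulates, and the pivalate is neither reduced nor expected to migrate at low temperature.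

Step 4
Reactants: 7 (2R,3R)-3-hydroxy-2-(hydroxymethyl)-2-methyl-7-(trimethylsilyl)hept-6-yn-1-yl 2,2-dimethylpropanoate
Product: 8 [(4R,5R)-2,2,5-trimethyl-4-[4-(trimethylsilyl)but-3-yn-1-yl]-1,3-dioxan-5-yl]methyl 2,2-dimethylpropanoate
Conditions: 2,2-dimethoxypropane, PPTS (cat.), CH2Cl2, rt
Reagents that add atoms: 2,2-dimethoxypropane, COC(C)(C)OC
Why: Acid-catalysed acetonide formation (transketalisation) of the only free 1,3-diol, so the carbon that came from the vinyl group becomes the ring CH2O while the original hydroxymethyl carbon stays exocyclic; this exchange of roles places the C5 methyl cis to the C4 side chain, the relative configuration the target needs.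

Step 5
Reactants: 8 [(4R,5R)-2,2,5-trimethyl-4-[4-(trimethylsilyl)but-3-yn-1-yl]-1,3-dioxan-5-yl]methyl 2,2-dimethylpropanoate
Product: 9 [(4R,5S)-2,2,5-trimethyl-4-[4-(trimethylsilyl)but-3-yn-1-yl]-1,3-dioxan-5-yl]methanol
Conditions: i-Bu2AlH (2.5 equiv), CH2Cl2, −78 °C; aq. potassium sodium tartrate work-up
Reagents that add atoms: none
Why: Reductive cleavage of the pivalate ester by the aluminium hydride; acetonide and alkynylsilane are inert at low temperature (basic methanolysis is avoided because it would remove the alkynylsilane).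

Step 6
Reactants: 9 [(4R,5S)-2,2,5-trimethyl-4-[4-(trimethylsilyl)but-3-yn-1-yl]-1,3-dioxan-5-yl]methanol
Product: 10 (4R,5S)-2,2,5-trimethyl-4-[4-(trimethylsilyl)but-3-yn-1-yl]-1,3-dioxane-5-carbaldehyde
Conditions: Dess–Martin periodinane, CH2Cl2, 0 °C to rt
Reagents that add atoms: none
Why: Dess–Martin oxidation of the neopentyl primary alcohol; the aldehyde formed has no α-hydrogen, so the quaternary centre cannot epimerise.

Step 7
Reactants: 10 (4R,5S)-2,2,5-trimethyl-4-[4-(trimethylsilyl)but-3-yn-1-yl]-1,3-dioxane-5-carbaldehyde
Product: 11 (4R,5S)-5-(2,2-dibromoethenyl)-2,2,5-trimethyl-4-[4-(trimethylsilyl)but-3-yn-1-yl]-1,3-dioxane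
Conditions: CBr4, PPh3, CH2Cl2, 0 °C
Reagents that add atoms: carbon tetrabromide, BrC(Br)(Br)Br
Why: First stage of the Corey–Fuchs alkyne synthesis (Wittig-type reaction of Ph3P=CBr2 with the non-enolisable aldehyde); no stereocentre is touched.

Step 8
Reactants: 11 (4R,5S)-5-(2,2-dibromoethenyl)-2,2,5-trimethyl-4-[4-(trimethylsilyl)but-3-yn-1-yl]-1,3-dioxane; 12 methacrolein (2-methylprop-2-enal)
Product: 15 1-[(4R,5S)-4-(but-3-yn-1-yl)-2,2,5-trimethyl-1,3-dioxan-5-yl]-4-methylpent-4-en-1-yn-3-ol (both carbinol epimers), via lithium alkynide 13 (not isolated), via C-silyl enynol lithium alkoxide 14 (not isolated)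
Conditions: n-BuLi (2.1 equiv), THF, −78 to 0 °C; methacrolein, −78 °C; then MeOH, K2CO3 (cat.), rt
Reagents that add atoms: none
Why: The second Corey–Fuchs stage (bromine–lithium exchange, Fritsch–Buttenberg–Wiechell 1,2-shift, deprotonation) gives the lithium alkynide, which adds 1,2 to methacrolein, and methanolysis removes the alkynylsilane; the new carbinol centre forms as a mixture, which is harmless because it becomes sp2 in step 11.

Step 9
Reactants: 15 1-[(4R,5S)-4-(but-3-yn-1-yl)-2,2,5-trimethyl-1,3-dioxan-5-yl]-4-methylpent-4-en-1-yn-3-ol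
Product: 17 4-methyl-1-{(4R,5S)-2,2,5-trimethyl-4-[(3E)-3-methyl-4-(4,4,5,5-tetramethyl-1,3,2-dioxaborolan-2-yl)but-3-en-1-yl]-1,3-dioxan-5-yl}pent-4-en-1-yn-3-ol, via alkenylalane 16 (not isolated)
Conditions: AlMe3 (4 equiv), Cp2ZrCl2 (0.3 equiv), H2O (1 equiv), CH2Cl2, −25 °C; then 2-methoxy-4,4,5,5-tetramethyl-1,3,2-dioxaborolane, 0 °C to rt
Reagents that add atoms: trimethylaluminium, C[Al](C)C; 2-methoxy-4,4,5,5-tetramethyl-1,3,2-dioxaborolane, COB1OC(C)(C)C(C)(C)O1
Why: Zirconium-catalysed Negishi carboalumination adds methyl and aluminium syn across the terminal alkyne (methyl to the internal carbon) and the alkenylalane is transmetalated to boron with retention, so boron ends cis to the methyl group ((E)-alkenyl boronate); the alcohol is masked as its aluminium alkoxide, and the hindered internal alkyne and the 1,1-disubstituted alkene are not carbometalated.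

Step 10
Reactants: 17 the (E)-alkenyl pinacol boronate enynol
Product: 18 pivalate ester of 17 (3-pivaloyloxy-1,4-enyne)
Conditions: PivCl, Et3N, DMAP (cat.), CH2Cl2, 0 °C to rt
Reagents that add atoms: pivaloyl chloride, CC(C)(C)C(Cl)=O
Why: DMAP-catalysed acyl transfer to the secondary propargylic alcohol; boronate and acetonide are inert.

Step 11
Reactants: 18 pivalate ester of 17
Product: 20 3-methyl-5-{(4R,5S)-2,2,5-trimethyl-4-[(3E)-3-methyl-4-(4,4,5,5-tetramethyl-1,3,2-dioxaborolan-2-yl)but-3-en-1-yl]-1,3-dioxan-5-yl}cyclopent-2-en-1-one (both epimers at the ring CH), via cyclopentadienyl pivalate 19 (not isolated)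
Conditions: Ph3PAuCl (5 mol%), AgSbF6 (5 mol%), MeCN, H2O (2 equiv), −20 °C to rt
Reagents that add atoms: none
Why: Gold-catalysed Rautenstrauch rearrangement: 1,2-pivaloyloxy shift on the gold-activated alkyne, five-membered ring closure between the alkyne terminus and the alkene CH2 through a pentadienyl-cation-like species, and hydrolysis of dienyl pivalate 19 give the 3-methylcyclopent-2-enone; the new ring CH forms as both epimers, which converge in step 12.

Step 12
Reactants: 20 the 5-substituted 3-methylcyclopent-2-enone
Product: 22 intramolecular Diels–Alder adduct (1-silyloxy-3-methylnorbornene core carrying endo-pinacolboryl on C6 and endo-methyl on C5; C7 on its side facing C5–C6 and exo-C5 are bridged by the chain C(CH3)(CH2O)–CH(O)–CH2–CH2 whose two oxygens form the acetonide), via silyl dienol ether 21 (not isolated)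
Conditions: TBSOTf, Et3N, CH2Cl2, 0 °C; then toluene (high dilution), BHT (cat.), 170 °C, sealed tube
Reagents that add atoms: tert-butyldimethylsilyl triflate, CC(C)(C)[Si](C)(C)OS(=O)(=O)C(F)(F)F
Why: Soft enolisation gives the silyl dienol ether, whose cyclopentadiene tautomers equilibrate by 1,5-hydrogen shifts at the reaction temperature, and the intramolecular Diels–Alder reaction should drain the 5-alkyl tautomer 21 because the 1-alkyl tautomer could only react by joining two fully substituted carbons next to the quaternary centre; the silyloxy-bearing terminus bonds to the boron-bearing carbon and the unsubstituted, most nucleophilic terminus to the methyl-bearing carbon (electronically matched and least hindered), the (E)-geometry places boron and methyl endo and the tether exo, and of the two chair-like seven-membered transition states the one with the ring C–O bond of the carbinol carbon pointing outward (hydrogen inward, towards the two-carbon bridge) should be the less strained, which fixes the five new stereocentres relative to the two old ones.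

Step 13
Reactants: 22 the endo-boronate adduct
Product: 23 the corresponding endo secondary alcohol (bridgehead silyl ether retained)
Conditions: H2O2 (30% aq.), NaOH, THF, 0 °C to rt
Reagents that add atoms: hydrogen peroxide, OO
Why: Oxidation of the carbon–boron bond (1,2-shift of carbon from boron to peroxide oxygen) proceeds with retention, so the hydroxyl is endo; β-elimination of the neighbouring silyloxy group would need a bridgehead alkene and cannot occur.

Step 14
Reactants: 23 the endo alcohol
Product: 24 the endo methanesulfonate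
Conditions: MsCl, Et3N, DMAP (cat.), CH2Cl2, 0 °C
Reagents that add atoms: methanesulfonyl chloride, CS(Cl)(=O)=O
Why: Sulfonylation of the only free hydroxyl via sulfene; the C–O bond is untouched, so the leaving group stays endo.

Step 15
Reactants: 24 the endo methanesulfonate
Product: 26 acetonide of the tricyclic enone (bicyclo[3.1.1]hept-3-en-2-one core with the four-carbon bridge across the two one-carbon bridges), via bridgehead alkoxide 25 (not isolated)
Conditions: TBAF (1.0 M in THF, dried over 4 Å MS), THF, 0 to 40 °C
Reagents that add atoms: none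
Why: Proposed new method: fluoride removes the bridgehead silyl group and the tertiary alkoxide 25 collapses to the ketone while the one-carbon bridge CH (the carbon bearing the quaternary centre) shifts from the carbinol carbon to the adjacent mesylate-bearing carbon and expels mesylate, an anionic semipinacol 1,2-shift whose closest known relatives are the base-induced pinacol-type rearrangement of vicinal hydroxy sulfonates and the quasi-Favorskii shift of bridged α-halo ketones, whereas a norbornane-to-bicyclo[3.1.1]heptane contraction of this kind is not established. The cyclobutane is closed by this suprafacial 1,2-alkyl shift (contraction of the five-membered ring made of the carbinol carbon, the bridge CH, the other bridgehead and the two sp3 carbons of the two-carbon bridge), and in the same event the cyclopentene ring grows to the six-membered enone ring. The only new stereocentre, the cyclobutane CH next to the carbonyl, arises by inversion at the mesylate carbon because the migrating carbon enters from the exo face opposite the endo leaving group; the migrating carbon keeps its configuration and the rigid cage allows no alternative. The selectivity needed is migration of the bridge carbon and not of the vinylic carbon: only the bridgehead–bridge bond is antiperiplanar to the endo C–O bond (the vinylic bond is antiperiplanar to the exo position), and under anionic, non-ionising conditions no free cation forms that the alkene could capture. The mesylate carbon has no β-hydrogen, the alkoxide has no leaving group in a 1,3-relation, and the alkoxide oxygen is gauche to the leaving group, so elimination, Grob cleavage and oxirane formation are excluded. Formation of the conjugated carbonyl and release of mesylate should outweigh the additional strain of the bicyclo[3.1.1]heptenone.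

Step 16
Reactants: 26 acetonide of the tricyclic enone
Product: 27 tricyclic enone diol (secondary hydroxyl on the ring CH next to the quaternary carbon, hydroxymethyl on that quaternary carbon)
Conditions: AcOH/H2O/THF (3:1:1), 40 °C
Reagents that add atoms: none
Why: Mild acid-catalysed acetal hydrolysis; the enone has no epimerisable centre (its α-positions are a bridgehead and a vinylic carbon) and the conditions are too mild for cyclobutane opening.

Step 17
Reactants: 27 tricyclic enone diol; 28 angelic acid ((Z)-2-methylbut-2-enoic acid)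
Product: 29 primary monoangelate of 27 (secondary hydroxyl free)
Conditions: angelic acid (1.2 equiv), 2,4,6-trichlorobenzoyl chloride (1.2 equiv), Et3N, toluene, rt; then 27, toluene, rt to 40 °C
Reagents that add atoms: none
Why: Yamaguchi-type esterification: the preformed angelic 2,4,6-trichlorobenzoic mixed anhydride acylates the primary hydroxyl well before the hindered secondary one, and no nucleophilic catalyst is present that would isomerise the (Z)-2-methylbut-2-enoate to the (E)-isomer.

Step 18
Reactants: 29 primary monoangelate of 27; 28 angelic acid ((Z)-2-methylbut-2-enoic acid)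
Product: 30 target diangelate CNP0240716.2
Conditions: angelic acid (4 equiv), 2,4,6-trichlorobenzoyl chloride (4 equiv), Et3N, toluene, rt; then 29, toluene, 80 °C
Reagents that add atoms: none
Why: Second Yamaguchi-type esterification under forcing conditions: excess mixed anhydride in hot toluene acylates the hindered secondary hydroxyl next to the quaternary carbon, again without a nucleophilic catalyst so that the (Z)-geometry of both esters is kept.

**Compound list**
1 | 5-(trimethylsilyl)pent-4-yn-1-ol | C[Si](C)(C)C#CCCCO | starting material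
2 | 2-methyl-2-vinyloxirane (isoprene monoxide, racemic) | CC1(C=C)CO1 | starting material
3 | 5-(trimethylsilyl)pent-4-ynal | C[Si](C)(C)C#CCCC=O | intermediate
4 | (2R,3R)-2-ethenyl-2-methyl-7-(trimethylsilyl)hept-6-yne-1,3-diol | OC[C@@](C)(C=C)[C@H](O)CCC#C[Si](C)(C)C | intermediate
5 | (2R,3R)-2-ethenyl-3-hydroxy-2-methyl-7-(trimethylsilyl)hept-6-yn-1-yl 2,2-dimethylpropanoate | CC(C)(C)C(=O)OC[C@@](C)(C=C)[C@H](O)CCC#C[Si](C)(C)C | intermediate
6 | 1,2,4-trioxolane (ozonide) of 5 | CC(C)(C)C(=O)OC[C@@](C)(C1OCOO1)[C@H](O)CCC#C[Si](C)(C)C | intermediate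
7 | (2R,3R)-3-hydroxy-2-(hydroxymethyl)-2-methyl-7-(trimethylsilyl)hept-6-yn-1-yl 2,2-dimethylpropanoate | CC(C)(C)C(=O)OC[C@@](C)(CO)[C@H](O)CCC#C[Si](C)(C)C | intermediate
8 | [(4R,5R)-2,2,5-trimethyl-4-[4-(trimethylsilyl)but-3-yn-1-yl]-1,3-dioxan-5-yl]methyl 2,2-dimethylpropanoate | CC1(C)OC[C@](C)(COC(=O)C(C)(C)C)[C@@H](CCC#C[Si](C)(C)C)O1 | intermediate
9 | [(4R,5S)-2,2,5-trimethyl-4-[4-(trimethylsilyl)but-3-yn-1-yl]-1,3-dioxan-5-yl]methanol | CC1(C)OC[C@](C)(CO)[C@@H](CCC#C[Si](C)(C)C)O1 | intermediate
10 | (4R,5S)-2,2,5-trimethyl-4-[4-(trimethylsilyl)but-3-yn-1-yl]-1,3-dioxane-5-carbaldehyde | CC1(C)OC[C@](C)(C=O)[C@@H](CCC#C[Si](C)(C)C)O1 | intermediate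
11 | (4R,5S)-5-(2,2-dibromoethenyl)-2,2,5-trimethyl-4-[4-(trimethylsilyl)but-3-yn-1-yl]-1,3-dioxane | CC1(C)OC[C@](C)(C=C(Br)Br)[C@@H](CCC#C[Si](C)(C)C)O1 | intermediate
12 | methacrolein | CC(=C)C=O | starting material
13 | lithium alkynide from 11 | CC1(C)OC[C@](C)(C#C[Li])[C@@H](CCC#C[Si](C)(C)C)O1 | intermediate
14 | lithium alkoxide of the C-silyl enynol | CC1(C)OC[C@](C)(C#CC(O[Li])C(C)=C)[C@@H](CCC#C[Si](C)(C)C)O1 | intermediate
15 | 1-[(4R,5S)-4-(but-3-yn-1-yl)-2,2,5-trimethyl-1,3-dioxan-5-yl]-4-methylpent-4-en-1-yn-3-ol | CC1(C)OC[C@](C)(C#CC(O)C(C)=C)[C@@H](CCC#C)O1 | intermediate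
16 | (E)-alkenyl(dimethyl)alane, hydroxyl as dimethylaluminium alkoxide | CC1(C)OC[C@](C)(C#CC(O[Al](C)C)C(C)=C)[C@@H](CC/C(C)=C/[Al](C)C)O1 | intermediate
17 | (E)-alkenyl pinacol boronate enynol | CC1(C)OC[C@](C)(C#CC(O)C(C)=C)[C@@H](CC/C(C)=C/B2OC(C)(C)C(C)(C)O2)O1 | intermediate
18 | pivalate of 17 | CC1(C)OC[C@](C)(C#CC(OC(=O)C(C)(C)C)C(C)=C)[C@@H](CC/C(C)=C/B2OC(C)(C)C(C)(C)O2)O1 | intermediate
19 | 1-alkyl-4-methyl-2-pivaloyloxycyclopenta-1,3-diene | CC1=CC(OC(=O)C(C)(C)C)=C(C1)[C@@]2(C)COC(C)(C)O[C@@H]2CC/C(C)=C/B3OC(C)(C)C(C)(C)O3 | intermediate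
20 | 5-substituted 3-methylcyclopent-2-en-1-one (boronate, acetonide) | O=C1C=C(C)CC1[C@@]2(C)COC(C)(C)O[C@@H]2CC/C(C)=C/B3OC(C)(C)C(C)(C)O3 | intermediate
21 | tert-butyldimethylsilyl dienol ether (reactive 5-alkyl tautomer drawn) | CC1=CC([C@@]2(C)COC(C)(C)O[C@@H]2CC/C(C)=C/B3OC(C)(C)C(C)(C)O3)C(O[Si](C)(C)C(C)(C)C)=C1 | intermediate
22 | intramolecular Diels–Alder adduct (bridgehead OTBS, endo-Bpin) | CC1(C)OC[C@]2(C)[C@@H]3[C@@]4(O[Si](C)(C)C(C)(C)C)C=C(C)[C@@H]3[C@@](C)(CC[C@H]2O1)[C@@H]4B5OC(C)(C)C(C)(C)O5 | intermediate
23 | endo alcohol | CC1(C)OC[C@]2(C)[C@@H]3[C@@]4(O[Si](C)(C)C(C)(C)C)C=C(C)[C@@H]3[C@@](C)(CC[C@H]2O1)[C@@H]4O | intermediate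
24 | endo methanesulfonate | CC1(C)OC[C@]2(C)[C@@H]3[C@@]4(O[Si](C)(C)C(C)(C)C)C=C(C)[C@@H]3[C@@](C)(CC[C@H]2O1)[C@@H]4OS(C)(=O)=O | intermediate
25 | bridgehead alkoxide (tetrabutylammonium salt) | CC1(C)OC[C@]2(C)[C@@H]3[C@@]4([O-])C=C(C)[C@@H]3[C@@](C)(CC[C@H]2O1)[C@@H]4OS(C)(=O)=O.CCCC[N+](CCCC)(CCCC)CCCC | intermediate
26 | acetonide of the tricyclic enone | CC1(C)OC[C@]2(C)[C@@H]3[C@H]4C(=O)C=C(C)[C@@H]3[C@@]4(C)CC[C@H]2O1 | intermediate
27 | tricyclic enone diol | OC[C@]1(C)[C@@H]2[C@H]3C(=O)C=C(C)[C@@H]2[C@@]3(C)CC[C@H]1O | intermediate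
28 | angelic acid | C/C=C(/C)C(=O)O | starting material
29 | primary monoangelate of 27 | C/C=C(/C)C(=O)OC[C@]1(C)[C@@H]2[C@H]3C(=O)C=C(C)[C@@H]2[C@@]3(C)CC[C@H]1O | intermediate
30 | CNP0240716.2 (diangelate) | C/C=C(/C)C(=O)OC[C@]1(C)[C@@H]2[C@H]3C(=O)C=C(C)[C@@H]2[C@@]3(C)CC[C@H]1OC(=O)/C(C)=C\C | target

**Step count**
Total steps: 18. Longest linear sequence: 18 steps (1 to 30).

**Steps most likely to fail**

Step 15 (Proposed new method). What may go wrong: ionisation of the mesylate before the hindered bridgehead silyl ether is cleaved, leading to migration of the vinylic carbon or capture by the alkene; or an oxyanion-accelerated cycloreversion of the norbornene instead of the 1,2-shift. Fallback with known reaction types, avoiding the oxyanion: it sets out from 22. The carbon–boron bond is aminated with retention by lithiated methoxyamine (MeONH2, n-BuLi, THF, −78 to 60 °C) to give the endo primary amine F1. TBAF then frees the bridgehead alcohol to give amino alcohol F2. Diazotisation (NaNO2, aqueous AcOH, 0 °C) triggers a Tiffeneau–Demjanov-type deaminative semipinacol shift of the antiperiplanar bridge bond as nitrogen leaves from the endo face. This comes back to the route at 26.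

Step 12. What may go wrong: cycloaddition too slow for the weakly activated trisubstituted alkenyl boronate, so that the silyloxydiene dimerises or is desilylated; reaction through the wrong cyclopentadiene tautomer; or poor facial selectivity. Fallback with an ester-activated dienophile (normal electron demand, lower temperature): it sets out from 15. Carboalumination as in step 9 with a methyl chloroformate quench gives the (E)-enoate F3. Pivaloylation gives F4 and the gold-catalysed rearrangement gives enone ester F5. Silylation and heating in toluene at about 110 °C should give the endo-ester adduct F6. KOSiMe3 cleaves the ester to acid F7. A Curtius rearrangement (DPPA, Et3N, toluene, 80 °C, then KOSiMe3 and aqueous work-up) proceeds with retention to the amine F1 described under step 15, which is taken through F2 as described there. This comes back to the route at 26.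

Step 11. What may go wrong: 1,3-acyloxy migration to an allenyl pivalate, or slow ring closure at the alkyne carbon next to the quaternary centre. Fallback by classical 1,4-diketone aldol chemistry: it sets out from 10. A Wittig reaction with Ph3P=CHC(O)CH3 (toluene, 90 °C) gives the (E)-enone F8. Conjugate addition of (CH2=C(OEt))2CuLi (THF, −78 to −20 °C) gives the ethoxyvinyl ketone F9, and aqueous oxalic acid releases the 1,4-diketone F10. KOH in MeOH (50 °C) effects the intramolecular aldol condensation onto the unhindered ketone and removes the alkynylsilane, giving cyclopentenone F11. Luche reduction (NaBH4, CeCl3·7H2O) gives allylic alcohol F12, which tolerates the carboalumination–borylation of step 9 to give F13. Dess–Martin oxidation then comes back to the route at 20.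

**Further compounds**
F1 | step 15 | endo primary amine (bridgehead OTBS) | CC1(C)OC[C@]2(C)[C@@H]3[C@@]4(O[Si](C)(C)C(C)(C)C)C=C(C)[C@@H]3[C@@](C)(CC[C@H]2O1)[C@@H]4N
F2 | step 15 | endo amino bridgehead alcohol | CC1(C)OC[C@]2(C)[C@@H]3[C@@]4(O)C=C(C)[C@@H]3[C@@](C)(CC[C@H]2O1)[C@@H]4N
F3 | step 12 | (E)-methyl enoate enynol | CC1(C)OC[C@](C)(C#CC(O)C(C)=C)[C@@H](CC/C(C)=C/C(=O)OC)O1
F4 | step 12 | pivalate of F3 | CC1(C)OC[C@](C)(C#CC(OC(=O)C(C)(C)C)C(C)=C)[C@@H](CC/C(C)=C/C(=O)OC)O1
F5 | step 12 | cyclopentenone with tethered (E)-enoate | O=C1C=C(C)CC1[C@@]2(C)COC(C)(C)O[C@@H]2CC/C(C)=C/C(=O)OC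
F6 | step 12 | Diels–Alder adduct with endo methyl ester | CC1(C)OC[C@]2(C)[C@@H]3[C@@]4(O[Si](C)(C)C(C)(C)C)C=C(C)[C@@H]3[C@@](C)(CC[C@H]2O1)[C@@H]4C(=O)OC
F7 | step 12 | endo carboxylic acid | CC1(C)OC[C@]2(C)[C@@H]3[C@@]4(O[Si](C)(C)C(C)(C)C)C=C(C)[C@@H]3[C@@](C)(CC[C@H]2O1)[C@@H]4C(=O)O
F8 | step 11 | (E)-enone from 10 | CC1(C)OC[C@](C)(/C=C/C(C)=O)[C@@H](CCC#C[Si](C)(C)C)O1
F9 | step 11 | 1-ethoxyvinyl ketone | CC1(C)OC[C@](C)(C(CC(C)=O)C(=C)OCC)[C@@H](CCC#C[Si](C)(C)C)O1
F10 | step 11 | 1,4-diketone | CC1(C)OC[C@](C)(C(CC(C)=O)C(C)=O)[C@@H](CCC#C[Si](C)(C)C)O1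
F11 | step 11 | cyclopentenone with terminal alkyne | O=C1C=C(C)CC1[C@@]2(C)COC(C)(C)O[C@@H]2CCC#C
F12 | step 11 | cyclopentenol with terminal alkyne | OC1C=C(C)CC1[C@@]2(C)COC(C)(C)O[C@@H]2CCC#C
F13 | step 11 | cyclopentenol with (E)-alkenyl boronate | OC1C=C(C)CC1[C@@]2(C)COC(C)(C)O[C@@H]2CC/C(C)=C/B3OC(C)(C)C(C)(C)O3
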